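The earlier runs and the new flask come from a simulation with constants of no real substance; scatter was added.

The yield, the percentage of the charge standing as target at a given time, held still when the charge moved: the east run had 4.00 times the substrate of the north run, yet their last target readings lie 0.4 percentage points apart, at a scatter of 0.3 points per reading.

| flask | substrate | remark | time |
|---|---|---|---|
| north | 0.0055 M | run made earlier |  |
| east | 0.022 M | run made earlier |  |
| flask | 0.011 M |  | 3.0 h |

| run | time / h | target / % | side product B / % |
|---|---|---|---|
| north | 0.200 | 6.0 | 0.3 |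
| north | 0.417 | 16.6 | 0.1 |
| north | 1.00 | 28.2 | 0.9 |
| north | 2.50 | 31.1 | 2.1 |
| east | 0.200 | 6.6 | 0 |
| east | 0.417 | 16.5 | 0.1 |
| east | 1.00 | 28.1 | 0.3 |
| east | 2.50 | 30.7 | 1.5 |

(each reading ± 0.3 percentage points)

- concentration of target at 3.0 h, in M
- concentration of side product B at 3.0 h, in M
- concentration of intermediate B at 3.0 h, in M

The meeting on the flask opened with the analyst, who argued that a yield unmoved by the charge is what first-order steps give, so she took the mean of the last readings, 30.9 %, as the plateau yield of target, to be multiplied by the charge of the flask if it stood at the plateau.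

The kineticist asked whether the flask would be at the plateau by 3.0 h, and counted half-lives: in the two earlier runs the mean gap below that yield falls from 14 points at 0.417 h to 2.8 points at 1.00 h, a half-life read as 0.245 h, so that by his count 8.16 such half-lives fall before the asked time and the gap in the flask is reckoned at 0.0095 points, well under the scatter.

The meeting therefore committed to [target] = 0.00340 M in the flask, while the chair recorded that the mean last readings leave 67.3 % of the charge unseen, and that [intermediate B], never read, stayed open.

The forecast gave 0.00336 M for [target], 2.400 × 10⁻⁴ M for [side product B] and 2.000 × 10⁻⁶ M for [intermediate B], holding that the “intermediate is essentially gone”.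

The flask gives [target] = 0.00341 M, [side product B] = 2.28 × 10⁻⁴ M and [intermediate B] = 5.43 × 10⁻⁴ M.

    substrate → side product A (k = 5.40 × 10⁻⁴ s⁻¹)
    substrate → intermediate A (k = 3.40 × 10⁻⁴ s⁻¹)
    intermediate B ⇌ intermediate C (K = 0.650, k = 5.70 × 10⁻⁵ s⁻¹)
    intermediate A → target (k = 0.00130 s⁻¹)
    intermediate C → side product B (k = 4.00 × 10⁻⁴ s⁻¹)
    intermediate A → intermediate B (k = 3.20 × 10⁻⁴ s⁻¹)

The target in the flask is 31.0 % of its charge, in line with the yield of 30.9 % read from the runs. Carried to the neighbouring flask with 0.019 M of substrate and the same 3.0 h, that yield gives [target] = 0.00587 M, and the neighbour stands at 0.00589 M. Its [side product B] is 3.95 × 10⁻⁴ M, which is 2.08 % of its charge, against 2.08 % in the flask. Its [intermediate B] is 9.37 × 10⁻⁴ M, which is 4.93 % of that charge, against 4.93 % in the flask.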